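**Retrosynthetic overview**

1. The strategy rests on ring C, the 4H-pyran-4-one (O1, C2, C3, C4, C4a, C8a) of the flavone. It is the oxidised cyclisation product of a 2'-hydroxychalcone, so the O1–C2 bond is closed late, on a chalcone whose ring B already carries the C7''–C9'' glyceryl ether on O4'.
2. Chalcone: Cα–Cβ by Claisen–Schmidt condensation of 2'-hydroxy-4',6'-bis(benzyloxy)acetophenone with the ring-B aldehyde; the formyl group comes from an aryl bromide by Br/Li exchange and DMF.
3. Side chain: C7''–C8'' by Evans boron syn-aldol of an (R)-oxazolidinone aryloxyacetyl imide with O-benzylvanillin (fixes C8''), then reduction and Mitsunobu inversion at C7'' to reach erythro (7''R,8''S).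
4. Ring order: rings A, B and the guaiacyl ring are bought as arenes; ring C is the only ring formed. The endgame is desilylation, acetylation of the primary 9''-OH and hydrogenolysis of three benzyl ethers.

Key step: step 11

Remark: the target SMILES encodes the erythro (7''R,8''S) side chain (lignan numbering C7''/C8''/C9''). The ring-B formyl group is carried as a bromide, not as an acetal, because an aryl acetal would not tolerate the boron and silyl triflates; a syn-aldol plus inversion is used because its stereochemical outcome is secure.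

**Route**

Step 1
Reactants: 1 2',4',6'-trihydroxyacetophenone
Product: 2 2'-hydroxy-4',6'-bis(benzyloxy)acetophenone
Conditions: BnBr (2.1 equiv), K2CO3, DMF, rt
Reagents that add atoms: benzyl bromide BrCc1ccccc1
Why: Williamson O-benzylation alkylates the two free phenols, while the 2'-OH that is hydrogen-bonded to the acetyl carbonyl stays free, so the single phenol needed for ring C is kept.

Step 2
Reactants: 3 4-bromo-2,6-dimethoxyphenol; 4 (R)-4-benzyl-3-(chloroacetyl)oxazolidin-2-one
Product: 5 (R)-4-benzyl-3-[(4-bromo-2,6-dimethoxyphenoxy)acetyl]oxazolidin-2-one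
Conditions: K2CO3, NaI (cat.), acetone, 50 °C
Reagents that add atoms: none
Why: Williamson ether synthesis (SN2, iodide-assisted) of the acidic phenoxide on the α-chloro imide should be clean, because the weakly basic phenoxide does not cleave the imide and the auxiliary stereocentre is not involved.

Step 3
Reactants: 5 (R)-4-benzyl-3-[(4-bromo-2,6-dimethoxyphenoxy)acetyl]oxazolidin-2-one; 6 4-benzyloxy-3-methoxybenzaldehyde
Product: 8 (R)-4-benzyl-3-[(2R,3S)-3-(4-benzyloxy-3-methoxyphenyl)-2-(4-bromo-2,6-dimethoxyphenoxy)-3-hydroxypropanoyl]oxazolidin-2-one (syn adduct), via Z-dibutylboron enolate 7 (not isolated)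
Conditions: Bu2BOTf, iPr2NEt, CH2Cl2, −78 to 0 °C; then 6, −78 to 0 °C; pH 7 buffer, MeOH, H2O2, 0 °C
Reagents that add atoms: none
Why: Evans boron syn-aldol, in which the Z-boron enolate reacts through a Zimmerman–Traxler chair on the enolate face away from the benzyl group of the dipole-opposed (R)-oxazolidinone, so that C8'' is set in its final sense and C7'' is set syn to it (threo, 7''S,8''S after reduction).

Step 4
Reactants: 8 syn-aldol adduct
Product: 9 (1S,2S)-1-(4-benzyloxy-3-methoxyphenyl)-2-(4-bromo-2,6-dimethoxyphenoxy)propane-1,3-diol (threo)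
Conditions: NaBH4, THF/H2O (4:1), 0 °C to rt
Reagents that add atoms: none
Why: Reductive cleavage of the Evans auxiliary by borohydride attack on the activated exocyclic imide carbonyl should give the primary alcohol and leave the aryl bromide, the benzyl ether and both stereocentres untouched.

Step 5
Reactants: 9 threo diol
Product: 10 (1S,2S)-1-(4-benzyloxy-3-methoxyphenyl)-2-(4-bromo-2,6-dimethoxyphenoxy)-3-(tert-butyldimethylsilyloxy)propan-1-ol
Conditions: TBSCl (1.05 equiv), imidazole, CH2Cl2, 0 °C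
Reagents that add atoms: tert-butyldimethylsilyl chloride CC(C)(C)[Si](C)(C)Cl
Why: Silylation with TBSCl and imidazole is kinetically selective for the unhindered primary hydroxyl over the hindered secondary benzylic one.

Step 6
Reactants: 10 threo primary silyl ether
Product: 11 (1R,2S)-1-(4-benzyloxy-3-methoxyphenyl)-2-(4-bromo-2,6-dimethoxyphenoxy)-3-(tert-butyldimethylsilyloxy)propyl 4-nitrobenzoate
Conditions: 4-nitrobenzoic acid, PPh3, DIAD, THF, 0 °C to rt
Reagents that add atoms: 4-nitrobenzoic acid O=C(O)c1ccc(cc1)[N+](=O)[O-]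
Why: Mitsunobu reaction with an acidic carboxylic acid (the variant for hindered secondary alcohols) displaces the oxyphosphonium group by SN2 with inversion, turning 7''S into 7''R (erythro), and the electron-withdrawing β-aryloxy and β-silyloxymethyl groups disfavour benzylic ionisation.

Step 7
Reactants: 11 erythro 4-nitrobenzoate
Product: 12 (1R,2S)-1-(4-benzyloxy-3-methoxyphenyl)-2-(4-bromo-2,6-dimethoxyphenoxy)-3-(tert-butyldimethylsilyloxy)propan-1-ol (erythro)
Conditions: K2CO3 (cat.), MeOH/THF, rt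
Reagents that add atoms: none
Why: Base-catalysed transesterification removes the activated 4-nitrobenzoate by acyl–oxygen cleavage, so the C7'' configuration is retained and the silyl ether, aryl bromide and benzyl ether are inert.

Step 8
Reactants: 12 erythro alcohol
Product: 13 5-bromo-2-{[(1R,2S)-1-(4-benzyloxy-3-methoxyphenyl)-1,3-bis(tert-butyldimethylsilyloxy)propan-2-yl]oxy}-1,3-dimethoxybenzene
Conditions: TBSOTf, 2,6-lutidine, CH2Cl2, −78 to 0 °C
Reagents that add atoms: tert-butyldimethylsilyl triflate CC(C)(C)[Si](C)(C)OS(=O)(=O)C(F)(F)F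
Why: The silyl triflate with a hindered pyridine base silylates the hindered secondary benzylic alcohol under non-acidic conditions, without epimerisation.

Step 9
Reactants: 13 bis-silylated aryl bromide
Product: 15 4-{[(1R,2S)-1-(4-benzyloxy-3-methoxyphenyl)-1,3-bis(tert-butyldimethylsilyloxy)propan-2-yl]oxy}-3,5-dimethoxybenzaldehyde, via aryllithium 14 (not isolated)
Conditions: n-BuLi (1.1 equiv), THF, −78 °C; DMF, −78 to 0 °C; aq NH4Cl
Reagents that add atoms: N,N-dimethylformamide CN(C)C=O
Why: Bromine–lithium exchange at −78 °C is much faster than deprotonation next to the ether oxygens, and the aryllithium is formylated by DMF (Bouveault formylation), the hemiaminal collapsing to the aldehyde on work-up.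

Step 10
Reactants: 15 ring-B aldehyde; 2 2'-hydroxy-4',6'-bis(benzyloxy)acetophenone
Product: 16 (E)-1-[2,4-bis(benzyloxy)-6-hydroxyphenyl]-3-(4-{[(1R,2S)-1-(4-benzyloxy-3-methoxyphenyl)-1,3-bis(tert-butyldimethylsilyloxy)propan-2-yl]oxy}-3,5-dimethoxyphenyl)prop-2-en-1-one (2'-hydroxychalcone)
Conditions: KOH (50% aq), EtOH/THF, rt; then dilute AcOH to pH 6
Reagents that add atoms: none
Why: Claisen–Schmidt condensation, in which the acetophenone enolate adds to the non-enolisable aldehyde and E1cB dehydration gives the conjugated E-enone, under conditions that alkyl silyl ethers, benzyl ethers and the alkyl aryl ether tolerate.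

Step 11
Reactants: 16 2'-hydroxychalcone
Product: 19 5,7-bis(benzyloxy)-2-(4-{[(1R,2S)-1-(4-benzyloxy-3-methoxyphenyl)-1,3-bis(tert-butyldimethylsilyloxy)propan-2-yl]oxy}-3,5-dimethoxyphenyl)-4H-chromen-4-one (7'',9''-bis-O-silyl tri-O-benzyl guaiacylglyceryl tricin ether), via flavanone 17 (not isolated), via 3-iodoflavanone 18 (not isolated)
Conditions: I2 (0.1 equiv), DMSO, 110 °C, Ar; aq Na2S2O3 work-up
Reagents that add atoms: none
Why: Iodine promotes the oxa-Michael addition of the only free phenol (2'-OH) to the enone β-carbon to give flavanone 17, whose enol is iodinated at C3 to 18 and loses HI to give the pyranone, while DMSO reoxidises HI to I2 so that iodine is catalytic and DMSO is the terminal oxidant. The closest known reaction is the iodine/DMSO oxidative cyclisation of 2'-hydroxychalcones to flavones, the laboratory counterpart of the chalcone isomerase and flavone synthase sequence. Ring C is closed by a 6-endo-trig attack of the phenol oxygen on Cβ, which forms the O1–C2 bond. The C2 stereocentre of the flavanone is transient and is erased by the dehydrogenation, so no new stereocentre results and C7''/C8'' are spectators. The step needs 6-endo closure to the flavone and not 5-exo oxidative closure to the aurone, which the Michael polarisation of the enone under iodine/DMSO should secure, and it needs a single cyclising phenol, which the 6'-benzyl ether secures. It also needs the side chain to survive, which is secured by silylation of both hydroxyls, by the catalytic iodine loading and by the continuous removal of HI by DMSO.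

Step 12
Reactants: 19 silylated flavone
Product: 20 5,7-bis(benzyloxy)-2-(4-{[(1R,2S)-1-(4-benzyloxy-3-methoxyphenyl)-1,3-dihydroxypropan-2-yl]oxy}-3,5-dimethoxyphenyl)-4H-chromen-4-one
Conditions: TBAF, AcOH, THF, 0 °C to rt
Reagents that add atoms: none
Why: Fluoride-induced desilylation cleaves both Si–O bonds, and buffering with acetic acid keeps the flavone and the β-aryl ether away from free alkoxide.

Step 13
Reactants: 20 flavone diol
Product: 21 (2S,3R)-3-(4-benzyloxy-3-methoxyphenyl)-2-{4-[5,7-bis(benzyloxy)-4-oxo-4H-chromen-2-yl]-2,6-dimethoxyphenoxy}-3-hydroxypropyl acetate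
Conditions: AcCl (1.1 equiv), 2,4,6-collidine, CH2Cl2, −78 °C
Reagents that add atoms: acetyl chloride CC(=O)Cl
Why: Acylation with acetyl chloride and a hindered pyridine base at low temperature is kinetically selective for the primary 9''-hydroxyl over the hindered secondary benzylic 7''-hydroxyl, and no phenol is free at this stage.

Step 14
Reactants: 21 tri-O-benzyl 9''-acetate
Product: 22 (2S,3R)-2-[4-(5,7-dihydroxy-4-oxo-4H-chromen-2-yl)-2,6-dimethoxyphenoxy]-3-hydroxy-3-(4-hydroxy-3-methoxyphenyl)propyl acetate (target)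
Conditions: H2 (1 atm), 10% Pd/C, EtOAc/THF, rt
Reagents that add atoms: none
Why: Palladium-catalysed hydrogenolysis should cleave the three aryl benzyl ethers under neutral conditions that leave the flavone C2=C3 bond, the acetate and the benzylic alcohol intact.

**Compound list**

1 | 2',4',6'-trihydroxyacetophenone | CC(=O)c1c(O)cc(O)cc1O | starting material
2 | 2'-hydroxy-4',6'-bis(benzyloxy)acetophenone | CC(=O)c1c(O)cc(OCc2ccccc2)cc1OCc1ccccc1 | intermediate
3 | 4-bromo-2,6-dimethoxyphenol | COc1cc(Br)cc(OC)c1O | starting material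
4 | (R)-4-benzyl-3-(chloroacetyl)oxazolidin-2-one | O=C(CCl)N1[C@H](Cc2ccccc2)COC1=O | starting material
5 | (R)-4-benzyl-3-[(4-bromo-2,6-dimethoxyphenoxy)acetyl]oxazolidin-2-one | COc1cc(Br)cc(OC)c1OCC(=O)N1[C@H](Cc2ccccc2)COC1=O | intermediate
6 | 4-benzyloxy-3-methoxybenzaldehyde (O-benzylvanillin) | COc1cc(C=O)ccc1OCc1ccccc1 | starting material
7 | Z-dibutylboron enolate of imide 5 | CCCCB(CCCC)O/C(N1[C@H](Cc2ccccc2)COC1=O)=C\Oc1c(OC)cc(Br)cc1OC | intermediate
8 | (R)-4-benzyl-3-[(2R,3S)-3-(4-benzyloxy-3-methoxyphenyl)-2-(4-bromo-2,6-dimethoxyphenoxy)-3-hydroxypropanoyl]oxazolidin-2-one (syn adduct) | COc1cc([C@H](O)[C@H](C(=O)N2[C@H](Cc3ccccc3)COC2=O)Oc2c(OC)cc(Br)cc2OC)ccc1OCc1ccccc1 | intermediate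
9 | (1S,2S)-1-(4-benzyloxy-3-methoxyphenyl)-2-(4-bromo-2,6-dimethoxyphenoxy)propane-1,3-diol (threo) | COc1cc([C@H](O)[C@H](CO)Oc2c(OC)cc(Br)cc2OC)ccc1OCc1ccccc1 | intermediate
10 | (1S,2S)-1-(4-benzyloxy-3-methoxyphenyl)-2-(4-bromo-2,6-dimethoxyphenoxy)-3-(tert-butyldimethylsilyloxy)propan-1-ol | COc1cc([C@H](O)[C@H](CO[Si](C)(C)C(C)(C)C)Oc2c(OC)cc(Br)cc2OC)ccc1OCc1ccccc1 | intermediate
11 | (1R,2S)-1-(4-benzyloxy-3-methoxyphenyl)-2-(4-bromo-2,6-dimethoxyphenoxy)-3-(tert-butyldimethylsilyloxy)propyl 4-nitrobenzoate | COc1cc([C@@H](OC(=O)c2ccc(cc2)[N+](=O)[O-])[C@H](CO[Si](C)(C)C(C)(C)C)Oc2c(OC)cc(Br)cc2OC)ccc1OCc1ccccc1 | intermediate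
12 | (1R,2S)-1-(4-benzyloxy-3-methoxyphenyl)-2-(4-bromo-2,6-dimethoxyphenoxy)-3-(tert-butyldimethylsilyloxy)propan-1-ol (erythro) | COc1cc([C@@H](O)[C@H](CO[Si](C)(C)C(C)(C)C)Oc2c(OC)cc(Br)cc2OC)ccc1OCc1ccccc1 | intermediate
13 | 5-bromo-2-{[(1R,2S)-1-(4-benzyloxy-3-methoxyphenyl)-1,3-bis(tert-butyldimethylsilyloxy)propan-2-yl]oxy}-1,3-dimethoxybenzene | COc1cc([C@@H](O[Si](C)(C)C(C)(C)C)[C@H](CO[Si](C)(C)C(C)(C)C)Oc2c(OC)cc(Br)cc2OC)ccc1OCc1ccccc1 | intermediate
14 | aryllithium from 13 (lithium in place of bromine) | COc1cc([C@@H](O[Si](C)(C)C(C)(C)C)[C@H](CO[Si](C)(C)C(C)(C)C)Oc2c(OC)cc([Li])cc2OC)ccc1OCc1ccccc1 | intermediate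
15 | 4-{[(1R,2S)-1-(4-benzyloxy-3-methoxyphenyl)-1,3-bis(tert-butyldimethylsilyloxy)propan-2-yl]oxy}-3,5-dimethoxybenzaldehyde | COc1cc([C@@H](O[Si](C)(C)C(C)(C)C)[C@H](CO[Si](C)(C)C(C)(C)C)Oc2c(OC)cc(C=O)cc2OC)ccc1OCc1ccccc1 | intermediate
16 | (E)-2'-hydroxy-4',6'-bis(benzyloxy)chalcone carrying the bis-silylated erythro side chain on ring B | COc1cc([C@@H](O[Si](C)(C)C(C)(C)C)[C@H](CO[Si](C)(C)C(C)(C)C)Oc2c(OC)cc(/C=C/C(=O)c3c(O)cc(OCc4ccccc4)cc3OCc3ccccc3)cc2OC)ccc1OCc1ccccc1 | intermediate
17 | 5,7-bis(benzyloxy)flavanone with the same ring-B side chain (C2 epimers) | COc1cc([C@@H](O[Si](C)(C)C(C)(C)C)[C@H](CO[Si](C)(C)C(C)(C)C)Oc2c(OC)cc(C3CC(=O)c4c(OCc5ccccc5)cc(OCc5ccccc5)cc4O3)cc2OC)ccc1OCc1ccccc1 | intermediate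
18 | 3-iodo derivative of flavanone 17 (C2/C3 isomers) | COc1cc([C@@H](O[Si](C)(C)C(C)(C)C)[C@H](CO[Si](C)(C)C(C)(C)C)Oc2c(OC)cc(C3C(I)C(=O)c4c(OCc5ccccc5)cc(OCc5ccccc5)cc4O3)cc2OC)ccc1OCc1ccccc1 | intermediate
19 | 7'',9''-bis-O-TBS tri-O-benzyl guaiacylglyceryl tricin ether (flavone) | COc1cc([C@@H](O[Si](C)(C)C(C)(C)C)[C@H](CO[Si](C)(C)C(C)(C)C)Oc2c(OC)cc(-c3cc(=O)c4c(OCc5ccccc5)cc(OCc5ccccc5)cc4o3)cc2OC)ccc1OCc1ccccc1 | intermediate
20 | tri-O-benzyl erythro-guaiacylglyceryl tricin ether (7'',9''-diol) | COc1cc([C@@H](O)[C@H](CO)Oc2c(OC)cc(-c3cc(=O)c4c(OCc5ccccc5)cc(OCc5ccccc5)cc4o3)cc2OC)ccc1OCc1ccccc1 | intermediate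
21 | tri-O-benzyl erythro-guaiacylglyceryl tricin ether 9''-acetate | COc1cc([C@@H](O)[C@H](COC(C)=O)Oc2c(OC)cc(-c3cc(=O)c4c(OCc5ccccc5)cc(OCc5ccccc5)cc4o3)cc2OC)ccc1OCc1ccccc1 | intermediate
22 | (2S,3R)-2-[4-(5,7-dihydroxy-4-oxo-4H-chromen-2-yl)-2,6-dimethoxyphenoxy]-3-hydroxy-3-(4-hydroxy-3-methoxyphenyl)propyl acetate | COc1cc([C@@H](O)[C@H](COC(C)=O)Oc2c(OC)cc(-c3cc(=O)c4c(O)cc(O)cc4o3)cc2OC)ccc1O | target

**Step count and risks**

Total steps: 14. Longest linear sequence: 13 (steps 2–14, from 3 to 22).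

Steps most likely to fail:

1. Step 11 (key step). The hydrogen iodide formed in hot DMSO may strip or ionise the benzylic silyl ether or dealkylate the 5-O-benzyl ether, and oxidative 5-exo closure may compete. Fallback, iodine-free and in two stages: from chalcone 16, NaOAc in refluxing EtOH should effect the 6-endo oxa-Michael addition alone, and flavanone 17 would be isolated. Soft enolisation (TMSOTf, Et3N, CH2Cl2, 0 °C) should then give the trimethylsilyl enol ether F1, and Saegusa–Ito dehydrogenation (Pd(OAc)2, MeCN, rt) would return to the route at flavone 19.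

2. Step 6. The oxyphosphonium intermediate sits on an electron-rich benzylic carbon, so partial ionisation (loss of clean inversion) or E2 elimination to the enol ether may erode the erythro selectivity. Fallback by oxidation and reduction: from alcohol 10, Dess–Martin oxidation (NaHCO3-buffered, CH2Cl2, 0 °C) should give the α-aryloxy ketone F2. Chelation-controlled reduction with Zn(BH4)2 in Et2O at −30 °C, with hydride delivered to the face of the zinc chelate that carries the small C8''–H, should then give the erythro alcohol 12 directly, and the route resumes at step 8.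

3. Step 14. Once the para-phenol is unveiled, over-reduction may occur: hydrogenolysis of the benzylic C7''–O bond or saturation of C2=C3. Fallback by reordering the endgame: from flavone 19, hydrogenolysis (H2, Pd/C, EtOAc) while C7''–O is still silylated should give the triphenol bis-silyl ether F3. Desilylation (TBAF, AcOH, THF) would give the erythro-guaiacylglyceryl tricin ether F4, and lipase-catalysed transesterification (immobilised Candida antarctica lipase B, vinyl acetate, THF, 40 °C) should acetylate only the primary 9''-hydroxyl, arriving at target 22.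

**Further compounds**

F1 | step 11 | 4-O-trimethylsilyl enol ether of flavanone 17 (5,7-bis(benzyloxy)-4-trimethylsilyloxy-2H-chromene with the same ring-B side chain) | COc1cc([C@@H](O[Si](C)(C)C(C)(C)C)[C@H](CO[Si](C)(C)C(C)(C)C)Oc2c(OC)cc(C3C=C(O[Si](C)(C)C)c4c(OCc5ccccc5)cc(OCc5ccccc5)cc4O3)cc2OC)ccc1OCc1ccccc1
F2 | step 6 | (S)-1-(4-benzyloxy-3-methoxyphenyl)-2-(4-bromo-2,6-dimethoxyphenoxy)-3-(tert-butyldimethylsilyloxy)propan-1-one | COc1cc(C(=O)[C@H](CO[Si](C)(C)C(C)(C)C)Oc2c(OC)cc(Br)cc2OC)ccc1OCc1ccccc1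
F3 | step 14 | 7'',9''-bis-O-TBS erythro-guaiacylglyceryl tricin ether (three free phenols) | COc1cc([C@@H](O[Si](C)(C)C(C)(C)C)[C@H](CO[Si](C)(C)C(C)(C)C)Oc2c(OC)cc(-c3cc(=O)c4c(O)cc(O)cc4o3)cc2OC)ccc1O
F4 | step 14 | tricin 4'-O-[(7''R,8''S)-erythro-guaiacylglyceryl] ether | COc1cc([C@@H](O)[C@H](CO)Oc2c(OC)cc(-c3cc(=O)c4c(O)cc(O)cc4o3)cc2OC)ccc1O
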